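**Remarks on the chemistry (assumptions)**
- The SMILES is read as written: ring atoms are numbered C1 (ester carbinol), C2=C3(CH3), C4, C5, C6=C7(CH3), C8, C9, C10 (isopropyl). Both ring olefins have their ring carbons cis (2Z,6Z), C1 is R, C10 is S, and the ester oxygen and the isopropyl group are cis on the ring.
- Technical 1,5-dimethylcycloocta-1,5-diene (isoprene cyclodimer) contains the 1,6-dimethyl isomer. It is assumed that 1 is enriched by fractional distillation and that the remaining regioisomeric series is removed by chromatography at enone 6.
- 4-Acetoxy-3-methoxybenzoic acid 17 is taken as a commercial compound.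

## The problem

The target is the vanillate of a ten-membered carbocyclic dienol, numbered as in the remarks with C10 bonded to C1. A ten-membered carbocycle resists closure from an open chain (transannular strain, entropy). Here it also carries two trisubstituted olefins with the ring carbons cis on both, so the ring construction has to fix two olefin geometries as well. The two stereocentres C1 (R) and C10 (S) are contiguous, with oxygen and isopropyl cis. C10 has no function of its own and can only be reached through C1, to which it is α when C1 is a carbonyl group. The 1,5-diene in a medium ring is prone to acid-induced transannular cyclisation and to Cope rearrangement on heating, the C1 ester is allylic (ionisation by acid or zerovalent palladium), and the phenol is free, so late steps must be neutral or basic and cool.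

The feature that opens the route is this: C1, C2H=C3(CH3), C4H2, C5H2, C6H=C7(CH3) and C8H2 together are the eight-membered ring of the head-to-tail cyclodimer of isoprene, with both olefins already cis, the oxygen on C1 and C8 allylic. The missing atoms C9 and C10 (with its isopropyl group) can be attached to C1 as a vinyl group and slid into the ring between C1 and C8 by a 1,3-shift of C8 from C1 to C9. The same shift makes C1 a ketone with C10 α to it, so both stereocentres can then be set together by one reduction under dynamic kinetic resolution.

## Retrosynthesis

**Ester (20 ⇒ 19 ⇒ 16 + 17).** The acyl C–O bond is cut. Forming the C1–O bond by substitution instead would put the allylic centre C1 at risk (ionisation, attack at C3). Acylation of alcohol 16 with the chloride 18 of commercial acid 17 leaves C1 untouched. The phenol is carried as an acetate (19) so that 18 cannot acylate itself. The forward sequence needs a deprotection that spares the allylic ester and the acid-sensitive diene, which aminolysis of the aryl acetate provides.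

**Both stereocentres (16 ⇒ 15).** The C1–H bond is removed and the configuration at C10 is given up, leading back to racemic ketone 15. Setting C10 earlier would gain nothing, because C10 is created by protonation of an enolate in the ring-forming step and is enolisable in 15. The forward step must choose one carbonyl face by catalyst control, epimerise C10 faster than the slow enantiomer is reduced, and leave both olefins alone.

**Ring (15 ⇒ 12).** The C8–C9 bond is cut and C1–C8 is re-formed, giving the eight-membered tertiary carbinol 12, an isomer of 15. The neighbouring cuts (C1–C10, C9–C10, C6=C7) all lead to open chains in which two Z-trisubstituted olefins must be built and a ten-membered ring closed. Re-forming C1–C6 instead (a six-membered divinyl carbinol) brings a relative-configuration requirement that decides the C6=C7 geometry. In 12 both olefins are cis by ring constraint and its single stereocentre is destroyed in the step. The forward reaction is an alkoxide-accelerated 1,3-shift of the allylic carbon C8, which must win over the 3,3-shift.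

**Side chain (12 ⇒ 6 + 11; 11 ⇐ 10 ⇐ 9 ⇐ 7 + 8).** The C1–C10 bond is cut to enone 6 and a 3-methylbut-1-en-2-yl metal. This is the only cut that delivers C9, C10 and the isopropyl group in one piece. The regiodefined alkenyllithium 10 comes from the hydrazone 9 of ketone 7 and hydrazide 8. It is used as cerium reagent 11, because 6 has a doubly activated methylene (C8) that a basic reagent would deprotonate.

**Oxidation pattern (6 ⇒ 5 ⇒ 2 ⇒ 1).** No C–C bond is cut. Direct allylic oxidation of diene 1 could not tell its four allylic methylenes and two methyl groups apart. The oxygen is therefore placed on an olefin carbon (epoxide 2), moved to the tertiary allylic position (5) and transposed oxidatively to the β-methyl enone 6. Diene 1 is a C10 commodity that already holds C2–C8 and both cis olefins.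

## Roads not taken

**Alternative 1:** (the most obvious) cut C1–C10 in an open (2Z,6Z)-farnesyl chain. The forward key step would be an intramolecular carbonyl allylation of bromo-aldehyde A1 (Nozaki–Hiyama–Kishi reaction with CrCl2, or an umpoled allylpalladium/Et2Zn variant) to the homoallylic alcohol A2, followed by hydrogenation of the isopropenyl group and esterification. The chosen plan is better for four reasons:
- A1 needs both Z-trisubstituted olefins from acyclic olefin synthesis, a run-up of some six or seven steps.
- The closure is a true medium-ring cyclisation from a chain.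
- The cyclic transition state of the allylation gives the anti adduct, which in the ring is oxygen trans to the three-carbon unit. A2 therefore has the wrong relative configuration, is racemic without a chiral ligand, and needs an inversion at C1.
- A 1,1-disubstituted olefin must then be hydrogenated beside two trisubstituted ones.

**Alternative 2:** cut C8–C9 and re-form C1–C6, a four-carbon ring expansion by anionic oxy-Cope rearrangement (KH) of carbinol A4, made from isopiperitenone A3 and the same alkenyl metal. The nucleophile adds anti to the isopropenyl group, so the two alkenyl groups of A4 are trans. The chair transition state then carries C5 equatorial and delivers C6=C7 as E, giving dienone A5 (2Z,6E). The 6Z olefin would need the cis-dialkenyl carbinol, the disfavoured adduct. The eight-membered precursor 12 has no such requirement, since both olefins are already cis in a ring.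

**Alternative 3:** cut C6=C7 after setting C1 and C10 in an open chain. An auxiliary-controlled anti-aldol and chain extension would give diene alcohol A6, and ring-closing metathesis (second-generation Grubbs catalyst) would close the ring. The linear sequence is long (auxiliary on and off, reduction and homologation of the acyl carbon). A trisubstituted olefin formed by metathesis inside a strained ten-membered ring has little driving force against oligomers. The geometry of the new olefin would be decided by ring strain, not by design.

Key step: step 6

## Route

Step 1
Reactants: 1 (1Z,5Z)-1,5-dimethylcycloocta-1,5-diene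
Product: 2 (4Z)-1,5-dimethyl-9-oxabicyclo[6.1.0]non-4-ene (cis-fused mono-epoxide; racemic)
Conditions: mCPBA (1.0 equiv), NaHCO3, CH2Cl2, 0 °C
Reagents that add atoms: 3-chloroperoxybenzoic acid (mCPBA), OOC(=O)c1cccc(Cl)c1
Why: Prilezhaev epoxidation; the two olefins of 1 are equivalent, so one equivalent of peracid should give a single mono-epoxide, and syn addition keeps the ring carbons cis on the oxirane.

Step 2
Reactants: 2 (4Z)-1,5-dimethyl-9-oxabicyclo[6.1.0]non-4-ene
Product: 5 (2Z,5Z)-1,5-dimethylcycloocta-2,5-dien-1-ol (racemic), via hydroxy selenide 3 (not isolated), via selenoxide 4 (not isolated)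
Conditions: (PhSe)2, NaBH4, EtOH, reflux; then H2O2 (30%), THF, 0 to 25 °C
Reagents that add atoms: none
Why: Epoxide-to-allylic-alcohol conversion by selenide opening and selenoxide syn-elimination: benzeneselenolate opens the oxirane at the secondary carbon with inversion, and the selenoxide can only eliminate toward C3 because the carbinol carbon bears no hydrogen. A cis olefin is the only unstrained outcome in an eight-membered ring that already holds one cis olefin.

Step 3
Reactants: 5 (2Z,5Z)-1,5-dimethylcycloocta-2,5-dien-1-ol
Product: 6 (2Z,6Z)-3,7-dimethylcycloocta-2,6-dien-1-one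
Conditions: [C5H5NH][CrO3Cl] (2 equiv), Celite, CH2Cl2, 25 °C
Reagents that add atoms: pyridinium chlorochromate [C5H5NH][CrO3Cl], [O-][Cr](=O)(=O)Cl.c1cc[nH+]cc1 (its oxo oxygen becomes the carbonyl oxygen)
Why: Babler–Dauben oxidative transposition: the tertiary allylic chromate ester shifts [3,3] to the secondary allylic chromate with the more substituted olefin, which is oxidised to the β-methyl enone; the remote trisubstituted olefin does not react with the chromium reagent at room temperature.

Step 4
Reactants: 7 3-methylbutan-2-one; 8 2,4,6-tri(propan-2-yl)benzenesulfonohydrazide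
Product: 9 N'-[(2E)-3-methylbutan-2-ylidene]-2,4,6-tri(propan-2-yl)benzenesulfonohydrazide
Conditions: MeOH, cat. HCl, 25 °C, crystallisation
Reagents that add atoms: none
Why: Hydrazone condensation; the E isomer places the sulfonamide nitrogen syn to the methyl group, which fixes the site of the second deprotonation in step 5.

Step 5
Reactants: 9 N'-[(2E)-3-methylbutan-2-ylidene]-2,4,6-tri(propan-2-yl)benzenesulfonohydrazide; 6 (2Z,6Z)-3,7-dimethylcycloocta-2,6-dien-1-one
Product: 12 (2Z,6Z)-3,7-dimethyl-1-(3-methylbut-1-en-2-yl)cycloocta-2,6-dien-1-ol (racemic), via alkenyllithium 10 (not isolated), via alkenylcerium dichloride 11 (not isolated)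
Conditions: 9, s-BuLi (2.1 equiv), TMEDA/hexane, −78 to 0 °C; anhydrous CeCl3, THF, −78 °C; then 6, −78 °C; aq NH4Cl
Reagents that add atoms: none
Why: Shapiro reaction: the dianion of the hydrazone, deprotonated at the methyl group, loses sulfinate and N2 to give the 2-metallated 1-alkene 10 regiospecifically. After transmetallation to the weakly basic cerium reagent 11 it should add 1,2 to 6 without deprotonating the doubly activated C8 methylene; the new stereocentre is racemic and is destroyed in step 6.

Step 6
Reactants: 12 (2Z,6Z)-3,7-dimethyl-1-(3-methylbut-1-en-2-yl)cycloocta-2,6-dien-1-ol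
Product: 15 (2Z,6Z)-3,7-dimethyl-10-(propan-2-yl)cyclodeca-2,6-dien-1-one (racemic), via potassium alkoxide 13 (not isolated), via potassium enolate 14 (not isolated)
Conditions: KH, 18-crown-6, THF/HMPA, 0 to 25 °C; then aq NH4Cl, −78 °C
Reagents that add atoms: none
Why: Deprotonation gives alkoxide 13, whose oxyanion weakens the one adjacent σ-bond that can leave as an allyl anion, C1–C8 (C8 is allylic to C6=C7); this bond breaks within a contact ion pair and C8 rebonds to C9, the unsubstituted β-carbon of the 1-isopropylvinyl ketone, giving the cross-conjugated enolate 14. The closest known reaction type is the alkoxide-accelerated [1,3]-sigmatropic shift used as a two-carbon ring expansion of potassium 1-vinylcycloalk-3-en-1-olates, which gives cycloalk-5-enones with the ring olefin geometry retained. The ten-membered ring is closed by this 1,3-shift, formally an intramolecular conjugate (10-endo-trig) addition of C8 to C9 with loss of the C1–C8 bond, so no medium ring has to be closed from an open chain. C10 becomes a stereocentre only when 14 is protonated and is formed racemic by design, since it is enolisable and is set in step 7. The step needs the 1,3-shift to win over the 3,3-shift (bonding of C6 to C9) and over Michael closure of C8 onto C3: C6–C9 bonding needs a boat array bridged by C2–C5 across the tub-shaped ring, C3 is a fully substituted β-carbon, and the dissociating medium (crown ether, HMPA) is the one that favours the 1,3-path in the parent series. Both olefins should stay cis because C2=C3 is not involved and the allyl fragment C6–C7–C8 keeps C5 and C8 on the same side, the arrangement fixed in the eight-membered ring and also the preferred one of an alkyl-substituted allylpotassium.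

Step 7
Reactants: 15 (2Z,6Z)-3,7-dimethyl-10-(propan-2-yl)cyclodeca-2,6-dien-1-one (racemic)
Product: 16 (1R,2Z,6Z,10S)-3,7-dimethyl-10-(propan-2-yl)cyclodeca-2,6-dien-1-ol
Conditions: H2 (8 atm), RuCl2[(S)-xylbinap][(S)-daipen] (1 mol %), KOtBu (0.2 equiv), iPrOH, 25 °C
Reagents that add atoms: none
Why: Noyori asymmetric hydrogenation under dynamic kinetic resolution, as established for 2-alkylcycloalkanones: KOtBu epimerises C10 (the only enolisable α-CH) while the ruthenium hydride/amine catalyst, which reduces C=O and leaves C=C alone, delivers hydride to one carbonyl face (C1 R with this antipode, by analogy with alkenyl alkyl ketones). The (10S)-ketone, which can accept hydride on the face anti to its isopropyl group, should be the fast-reacting enantiomer, so that OH and isopropyl end up cis and both stereocentres are set in this one step.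

Step 8
Reactants: 16 (1R,2Z,6Z,10S)-3,7-dimethyl-10-(propan-2-yl)cyclodeca-2,6-dien-1-ol; 17 4-acetoxy-3-methoxybenzoic acid
Product: 19 (1R,2Z,6Z,10S)-3,7-dimethyl-10-(propan-2-yl)cyclodeca-2,6-dien-1-yl 4-acetoxy-3-methoxybenzoate, via acid chloride 18 (not isolated)
Conditions: 17, (COCl)2, cat. DMF, CH2Cl2, 0 to 25 °C, evaporate; then 16, Et3N, DMAP (cat.), CH2Cl2, 0 to 25 °C
Reagents that add atoms: none
Why: Acylation of the secondary allylic alcohol by the acid chloride under nucleophilic catalysis forms the ester at oxygen, so C1 keeps its configuration and the allylic system is never ionised; the phenol is masked as its acetate so that 18 cannot oligomerise.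

Step 9
Reactants: 19 (1R,2Z,6Z,10S)-3,7-dimethyl-10-(propan-2-yl)cyclodeca-2,6-dien-1-yl 4-acetoxy-3-methoxybenzoate
Product: 20 (1R,2Z,6Z,10S)-3,7-dimethyl-10-(propan-2-yl)cyclodeca-2,6-dien-1-yl 4-hydroxy-3-methoxybenzoate (target, CNP0306317.1)
Conditions: pyrrolidine (2 equiv), CH2Cl2, 0 °C
Reagents that add atoms: none
Why: Aminolysis of the aryl acetate, a phenyl ester far more electrophilic than the hindered secondary alkyl benzoate, frees the phenol under neutral, cool conditions that spare the allylic ester and the acid- and heat-sensitive 1,5-diene.

## Compound list

1 | (1Z,5Z)-1,5-dimethylcycloocta-1,5-diene | C/C1=C/CC/C(C)=C\CC1 | starting material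
2 | (4Z)-1,5-dimethyl-9-oxabicyclo[6.1.0]non-4-ene, cis-fused, racemic (one enantiomer drawn) | C[C@]12CC/C=C(/C)CC[C@H]1O2 | intermediate
3 | (5Z)-1,5-dimethyl-2-(phenylselanyl)cyclooct-5-en-1-ol, OH and SePh trans, racemic (one enantiomer drawn) | C[C@]1(O)CC/C=C(/C)CC[C@@H]1[Se]c1ccccc1 | intermediate (not isolated)
4 | (5Z)-2-(benzeneseleninyl)-1,5-dimethylcyclooct-5-en-1-ol, selenoxide of 3 | C[C@]1(O)CC/C=C(/C)CC[C@@H]1[Se](=O)c1ccccc1 | intermediate (not isolated)
5 | (2Z,5Z)-1,5-dimethylcycloocta-2,5-dien-1-ol, racemic | CC1(O)/C=C\C/C(C)=C\CC1 | intermediate
6 | (2Z,6Z)-3,7-dimethylcycloocta-2,6-dien-1-one | O=C1/C=C(/C)CC/C=C(/C)C1 | intermediate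
7 | 3-methylbutan-2-one | CC(=O)C(C)C | starting material
8 | 2,4,6-tri(propan-2-yl)benzenesulfonohydrazide | CC(C)c1cc(C(C)C)c(S(=O)(=O)NN)c(C(C)C)c1 | starting material
9 | N'-[(2E)-3-methylbutan-2-ylidene]-2,4,6-tri(propan-2-yl)benzenesulfonohydrazide | C/C(=N\NS(=O)(=O)c1c(C(C)C)cc(C(C)C)cc1C(C)C)C(C)C | intermediate
10 | (3-methylbut-1-en-2-yl)lithium | [Li]C(=C)C(C)C | intermediate (not isolated)
11 | dichloro(3-methylbut-1-en-2-yl)cerium | Cl[Ce](Cl)C(=C)C(C)C | intermediate (not isolated)
12 | (2Z,6Z)-3,7-dimethyl-1-(3-methylbut-1-en-2-yl)cycloocta-2,6-dien-1-ol, racemic | C=C(C(C)C)C1(O)/C=C(/C)CC/C=C(/C)C1 | intermediate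
13 | potassium (2Z,6Z)-3,7-dimethyl-1-(3-methylbut-1-en-2-yl)cycloocta-2,6-dien-1-olate | C=C(C(C)C)C1([O-])/C=C(/C)CC/C=C(/C)C1.[K+] | intermediate (not isolated)
14 | potassium (2Z,6Z)-3,7-dimethyl-10-(propan-2-yl)cyclodeca-1(10),2,6-trien-1-olate | CC(C)C1=C([O-])/C=C(/C)CC/C=C(/C)CC1.[K+] | intermediate (not isolated)
15 | (2Z,6Z)-3,7-dimethyl-10-(propan-2-yl)cyclodeca-2,6-dien-1-one, racemic | O=C1/C=C(/C)CC/C=C(/C)CCC1C(C)C | intermediate
16 | (1R,2Z,6Z,10S)-3,7-dimethyl-10-(propan-2-yl)cyclodeca-2,6-dien-1-ol | O[C@H]1/C=C(/C)CC/C=C(/C)CC[C@H]1C(C)C | intermediate
17 | 4-acetoxy-3-methoxybenzoic acid | COc1cc(C(=O)O)ccc1OC(C)=O | starting material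
18 | 4-acetoxy-3-methoxybenzoyl chloride | COc1cc(C(=O)Cl)ccc1OC(C)=O | intermediate (not isolated)
19 | (1R,2Z,6Z,10S)-3,7-dimethyl-10-(propan-2-yl)cyclodeca-2,6-dien-1-yl 4-acetoxy-3-methoxybenzoate | COc1cc(C(=O)O[C@H]2/C=C(/C)CC/C=C(/C)CC[C@H]2C(C)C)ccc1OC(C)=O | intermediate
20 | (1R,2Z,6Z,10S)-3,7-dimethyl-10-(propan-2-yl)cyclodeca-2,6-dien-1-yl 4-hydroxy-3-methoxybenzoate | COc1cc(C(=O)O[C@H]2/C=C(/C)CC/C=C(/C)CC[C@H]2C(C)C)ccc1O | target

## Step count and least certain steps

Total step count: 9. Longest linear sequence: 8 (steps 1, 2, 3, 5, 6, 7, 8, 9 from diene 1); step 4 is a one-step branch to the alkenyl reagent.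

**Step 6 (key step).** The most likely failure is rebonding of the allyl fragment through its other terminus (C6 to C9, a 3,3-shift that only walks the substituent around the eight-membered ring). If the ion pair becomes long-lived, Michael closure of C8 onto C3 or loss of the C6=C7 geometry could follow. The cause is that the allyl anion is ambident and the tub-shaped ring can bring C6 near the vinyl terminus.

The fallback runs from 12 back to 15 and replaces the sigmatropic shift by a radical fragmentation and a separate ring closure. Photolysis of 12 with PhI(OAc)2 and I2 (hypoiodite reaction, cyclohexane, visible light) should generate the alkoxy radical. Its β-scission of the same C1–C8 bond gives an allyl radical, which iodine traps at the primary terminus as the open-chain allylic iodide (4Z,8Z)-10-iodo-5,9-dimethyl-2-(propan-2-yl)deca-1,4,8-trien-3-one F1. Slow addition of Bu3SnH/AIBN to F1 at high dilution (benzene, 80 °C) should then close the ten-membered ring: the regenerated allyl radical attacks through C8 on the unsubstituted terminus C9 of the 1-isopropylvinyl ketone, an allyl-radical macrocyclisation onto an enone of the kind used for cembranoid rings. Hydrogen transfer to the α-keto radical gives 15.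

**Step 7.** Three processes could spoil it:
- slow enolisation of the hindered C10–H, which would leave a plain kinetic resolution;
- base-induced γ-deprotonation, with migration or scrambling of the C2=C3 olefin;
- poor or reversed facial discrimination at C10 in the flexible ring, which would leave OH and isopropyl trans.

The fallback runs from 15 to 20 and answers a trans preference by inverting C1 during esterification instead of acylating with retention. Hydrogenation with the antipodal complex RuCl2[(R)-xylbinap][(R)-daipen] should then give the trans alcohol (1S,2Z,6Z,10S)-3,7-dimethyl-10-(propan-2-yl)cyclodeca-2,6-dien-1-ol F2. A Mitsunobu reaction of F2 with unprotected 4-hydroxy-3-methoxybenzoic acid (DIAD, PPh3, THF, 0 °C) should engage only the carboxylic acid, which is much more acidic than the phenol, and give 20 directly with inversion at C1. Steps 8 and 9 fall away.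

**Step 5.** The C8 methylene of 6 is both α to the carbonyl and allylic. Proton transfer to the alkenyl metal could outrun addition and return 6 or its conjugated isomer.

The fallback runs from 6 to 12 and builds the side chain from a much less basic nucleophile. Ethynylmagnesium bromide (THF, −20 °C) should add to 6 to give (2Z,6Z)-1-ethynyl-3,7-dimethylcycloocta-2,6-dien-1-ol F3. Copper-catalysed anti-carbomagnesiation of the propargylic alkoxide (iPrMgCl, 3 equiv, CuI 10 mol %, Et2O/THF, −20 to 25 °C; then aq NH4Cl) should place the isopropyl group on the internal alkyne carbon and give 12.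

**Step 3.** Under the acidic chromium conditions the product can enolise toward C8, so that the C6=C7 olefin migrates into conjugation or C8 is oxidised further.

The fallback runs from 5 to 6 and separates transposition from oxidation. Rhenium-catalysed 1,3-transposition of the hydroxyl group (O3ReOSiPh3, 2 mol %, Et2O, −50 to 0 °C) should give the secondary allylic alcohol (2Z,6Z)-3,7-dimethylcycloocta-2,6-dien-1-ol F4. Neutral oxidation of F4 with MnO2 (CH2Cl2, 25 °C) should give 6.

## Further compounds

F1 | step 6 | (4Z,8Z)-10-iodo-5,9-dimethyl-2-(propan-2-yl)deca-1,4,8-trien-3-one | C=C(C(C)C)C(=O)/C=C(/C)CC/C=C(/C)CI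
F2 | step 7 | (1S,2Z,6Z,10S)-3,7-dimethyl-10-(propan-2-yl)cyclodeca-2,6-dien-1-ol | O[C@@H]1/C=C(/C)CC/C=C(/C)CC[C@H]1C(C)C
F3 | step 5 | (2Z,6Z)-1-ethynyl-3,7-dimethylcycloocta-2,6-dien-1-ol (racemic) | C#CC1(O)/C=C(/C)CC/C=C(/C)C1
F4 | step 3 | (2Z,6Z)-3,7-dimethylcycloocta-2,6-dien-1-ol (racemic) | OC1/C=C(/C)CC/C=C(/C)C1
A1 | alternative 1 | (2Z,6Z,10E)-12-bromo-3,7,11-trimethyldodeca-2,6,10-trienal | O=C/C=C(/C)CC/C=C(/C)CC/C=C(\C)CBr
A2 | alternative 1 | (2Z,6Z)-3,7-dimethyl-10-(prop-1-en-2-yl)cyclodeca-2,6-dien-1-ol, OH and isopropenyl trans, racemic (one enantiomer drawn) | O[C@@H]1/C=C(/C)CC/C=C(/C)CC[C@H]1C(C)=C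
A3 | alternative 2 | 3-methyl-6-(prop-1-en-2-yl)cyclohex-2-en-1-one (isopiperitenone) | CC1=CC(=O)C(CC1)C(C)=C
A4 | alternative 2 | 3-methyl-1-(3-methylbut-1-en-2-yl)-6-(prop-1-en-2-yl)cyclohex-2-en-1-ol, alkenyl groups trans, racemic (one enantiomer drawn) | C=C(C(C)C)[C@@]1(O)C=C(C)CC[C@@H]1C(C)=C
A5 | alternative 2 | (2Z,6E)-3,7-dimethyl-10-(propan-2-yl)cyclodeca-2,6-dien-1-one | O=C1/C=C(/C)CC/C=C(\C)CCC1C(C)C
A6 | alternative 3 | (5Z,7R,8S)-5,11-dimethyl-8-(propan-2-yl)dodeca-1,5,11-trien-7-ol | O[C@@H](/C=C(/C)CCC=C)[C@@H](CCC(C)=C)C(C)C
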